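**Retrosynthetic overview**
- The C14 aldehyde is installed last: allylic C–H oxidation of a C14 methyl group (SeO2), then alcohol to aldehyde (MnO2).
- The ten-membered carbocycle and the α-methylene-γ-lactone are closed together by one CrCl2-mediated intramolecular allylation/lactonisation (C6–C7 bond) of a seco chain that already carries the C8 methacrylate, the C9 acetate and the cis-4,5-oxirane.
- The seco chain comes from late Sharpless epoxidation of a neryl alcohol (C4–C5 oxirane) and from acylative opening of a C7–C8 vinyl oxirane, which gives the C8 methacrylate and the allylic bromide at once.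
- The chain is joined at C9–C10 by NHK coupling of a (Z)-vinyl iodide (from nerol) with an epoxy aldehyde (from methyl 2-bromoacrylate and a stannyl allyl alcohol).
- Ring order: temporary C7–C8 oxirane, then C4–C5 oxirane, then carbocycle and lactone in the same operation.

Assumption: the SMILES is taken as drawn, i.e. (4R,5S,6S,7R,8S,9R) with a cis-fused 4,5-oxirane (C3 and C6 cis), a trans-fused 6,12-lactone, and C2 and C9 cis on the C1=C10 bond; germacrane numbering (C1–C15) is used for locants.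

**Step 1**
Reactants: 1 nerol
Product: 2 tert-butyl{[(2Z)-3,7-dimethylocta-2,6-dien-1-yl]oxy}dimethylsilane
Conditions: TBSCl, imidazole, DMF, 0 °C to rt
Reagents that add atoms: tert-butyldimethylsilyl chloride, CC(C)(C)[Si](C)(C)Cl
Why: Standard silylation of the primary allylic alcohol, so that the C6 oxygen survives the olefination, chromium and acylation steps; no stereocentre is formed.

**Step 2**
Reactants: 2 tert-butyl{[(2Z)-3,7-dimethylocta-2,6-dien-1-yl]oxy}dimethylsilane
Product: 4 (4Z)-6-[(tert-butyldimethylsilyl)oxy]-4-methylhex-4-enal, via distal epoxide 3 (not isolated)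
Conditions: mCPBA (1.0 equiv), CH2Cl2, −20 °C; then H5IO6, THF/Et2O, 0 °C
Reagents that add atoms: mCPBA, OOC(=O)c1cccc(Cl)c1
Why: Prilezhaev epoxidation takes the distal, more electron-rich trisubstituted alkene (the proximal one is deactivated by the allylic silyloxy group), and periodic acid then cleaves the epoxide through its diol (Malaprade-type cleavage) to the C1 aldehyde, destroying the racemic epoxide centre.

**Step 3**
Reactants: 4 (4Z)-6-[(tert-butyldimethylsilyl)oxy]-4-methylhex-4-enal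
Product: 5 tert-butyl{[(2Z,6Z)-7-iodo-3-methylocta-2,6-dien-1-yl]oxy}dimethylsilane
Conditions: EtPPh3I, n-BuLi, THF, 0 °C; I2, −78 °C; NaN(SiMe3)2, −20 °C; then 4, −78 °C to rt
Reagents that add atoms: ethyltriphenylphosphonium iodide, CC[P+](c1ccccc1)(c1ccccc1)c1ccccc1.[I-]; iodine, II
Why: Stork–Zhao olefination with the α-iodo ylide gives the (Z)-2-iodoalkene under kinetic Wittig control (iodine cis to the chain), which fixes the ring-cis geometry of the future C1=C10 bond.

**Step 4**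
Reactants: 6 methyl 2-bromoprop-2-enoate; 7 (2E)-3-(tributylstannyl)prop-2-en-1-ol
Product: 8 methyl (3E)-5-hydroxy-2-methylidenepent-3-enoate
Conditions: Pd(PPh3)4 (5 mol%), CuI (10 mol%), DMF, rt; product kept cold and used at once
Reagents that add atoms: none
Why: Stille cross-coupling of the α-bromoacrylate with the (E)-alkenylstannane proceeds with retention of alkene geometry and tolerates the free hydroxyl; no stereocentre is formed.

**Step 5**
Reactants: 8 methyl (3E)-5-hydroxy-2-methylidenepent-3-enoate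
Product: 9 methyl 2-[(2R,3R)-3-(hydroxymethyl)oxiran-2-yl]prop-2-enoate
Conditions: Ti(OiPr)4 (20 mol%), D-(−)-DIPT (24 mol%), t-BuOOH, 4 Å MS, CH2Cl2, −20 °C
Reagents that add atoms: tert-butyl hydroperoxide, CC(C)(C)OO
Why: Sharpless asymmetric epoxidation is directed by the allylic hydroxyl to the C7=C8 alkene only (the acrylate alkene is electron-poor and not allylic to the hydroxyl), and D-(−)-tartrate gives the (2R,3R)-epoxy alcohol, which sets C8.

**Step 6**
Reactants: 9 methyl 2-[(2R,3R)-3-(hydroxymethyl)oxiran-2-yl]prop-2-enoate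
Product: 10 methyl 2-[(2R,3S)-3-formyloxiran-2-yl]prop-2-enoate
Conditions: TEMPO (10 mol%), PhI(OAc)2, CH2Cl2, 0 °C to rt; used as a crude solution
Reagents that add atoms: none
Why: Oxoammonium (TEMPO/PhI(OAc)2) oxidation of the primary alcohol to the aldehyde is near-neutral and leaves the oxirane, the acrylate and the α-stereocentre untouched.

**Step 7**
Reactants: 5 tert-butyl{[(2Z,6Z)-7-iodo-3-methylocta-2,6-dien-1-yl]oxy}dimethylsilane; 10 methyl 2-[(2R,3S)-3-formyloxiran-2-yl]prop-2-enoate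
Product: 12 methyl 2-[(2R,3R)-3-[(1R,2Z,6Z)-8-[(tert-butyldimethylsilyl)oxy]-1-hydroxy-2,6-dimethylocta-2,6-dien-1-yl]oxiran-2-yl]prop-2-enoate, via alkenylchromium dichloride 11 (not isolated)
Conditions: CrCl2 (4 equiv), NiCl2 (1 mol%), DMSO, rt
Reagents that add atoms: none
Why: Nozaki–Hiyama–Kishi coupling, in which the alkenylchromium forms with retention of geometry and adds only to the aldehyde, and Felkin–Anh attack anti to the oxirane C8–O bond gives the 8,9-anti (erythro) alcohol, i.e. 9R.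

**Step 8**
Reactants: 12 methyl 2-[(2R,3R)-3-[(1R,2Z,6Z)-8-[(tert-butyldimethylsilyl)oxy]-1-hydroxy-2,6-dimethylocta-2,6-dien-1-yl]oxiran-2-yl]prop-2-enoate
Product: 13 methyl 2-[(2R,3S)-3-[(1R,2Z,6Z)-1-acetoxy-8-[(tert-butyldimethylsilyl)oxy]-2,6-dimethylocta-2,6-dien-1-yl]oxiran-2-yl]prop-2-enoate
Conditions: Ac2O, pyridine, DMAP (cat.), CH2Cl2, 0 °C
Reagents that add atoms: acetic anhydride, CC(=O)OC(C)=O
Why: DMAP-catalysed acetylation of the only free hydroxyl fixes the C9 acetate before the neighbouring C8 oxygen is unmasked (the C8 descriptor changes from R to S only because of CIP priorities).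

**Step 9**
Reactants: 13 methyl 2-[(2R,3S)-3-[(1R,2Z,6Z)-1-acetoxy-8-[(tert-butyldimethylsilyl)oxy]-2,6-dimethylocta-2,6-dien-1-yl]oxiran-2-yl]prop-2-enoate
Product: 14 methyl (2Z,4S,5R,6Z,10Z)-5-acetoxy-2-(bromomethyl)-12-[(tert-butyldimethylsilyl)oxy]-6,10-dimethyl-4-[(2-methylprop-2-enoyl)oxy]dodeca-2,6,10-trienoate
Conditions: methacryloyl chloride, LiBr (excess), MeCN, −20 to 0 °C
Reagents that add atoms: methacryloyl chloride, C=C(C)C(Cl)=O; lithium bromide, [Li+].[Br-]
Why: Acylative ring-opening of an epoxide by an acyl bromide (made in the flask by halide exchange) keeps the oxirane oxygen on C8 with retention and acylates it, while bromide enters at the allylic or vinylogous carbon (SN2 or SN2') and excess bromide equilibrates the product to the conjugated primary allylic bromide, so C7 is no longer a stereocentre.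

**Step 10**
Reactants: 14 methyl (2Z,4S,5R,6Z,10Z)-5-acetoxy-2-(bromomethyl)-12-[(tert-butyldimethylsilyl)oxy]-6,10-dimethyl-4-[(2-methylprop-2-enoyl)oxy]dodeca-2,6,10-trienoate
Product: 15 methyl (2Z,4S,5R,6Z,10Z)-5-acetoxy-2-(bromomethyl)-12-hydroxy-6,10-dimethyl-4-[(2-methylprop-2-enoyl)oxy]dodeca-2,6,10-trienoate
Conditions: aq. HF (48%), MeCN, 0 °C
Reagents that add atoms: none
Why: Acidic fluoride desilylation cleaves the primary TBS ether without an amine base, so the esters and the electrophilic allylic bromide survive; no oxirane is present at this stage.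

**Step 11**
Reactants: 15 methyl (2Z,4S,5R,6Z,10Z)-5-acetoxy-2-(bromomethyl)-12-hydroxy-6,10-dimethyl-4-[(2-methylprop-2-enoyl)oxy]dodeca-2,6,10-trienoate
Product: 16 methyl (2Z,4S,5R,6Z)-5-acetoxy-2-(bromomethyl)-9-[(2R,3S)-3-(hydroxymethyl)-2-methyloxiran-2-yl]-6-methyl-4-[(2-methylprop-2-enoyl)oxy]nona-2,6-dienoate
Conditions: Ti(OiPr)4 (20 mol%), L-(+)-DIPT (24 mol%), t-BuOOH, 4 Å MS, CH2Cl2, −25 °C
Reagents that add atoms: tert-butyl hydroperoxide, CC(C)(C)OO
Why: Sharpless asymmetric epoxidation acts only on the single allylic alcohol, and with L-(+)-tartrate the (Z)-allylic alcohol gives the cis-oxirane with 4R,5S under reagent control (the minor diastereomer is removed by chromatography).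

**Step 12**
Reactants: 16 methyl (2Z,4S,5R,6Z)-5-acetoxy-2-(bromomethyl)-9-[(2R,3S)-3-(hydroxymethyl)-2-methyloxiran-2-yl]-6-methyl-4-[(2-methylprop-2-enoyl)oxy]nona-2,6-dienoate
Product: 17 methyl (2Z,4S,5R,6Z)-5-acetoxy-2-(bromomethyl)-9-[(2R,3R)-3-formyl-2-methyloxiran-2-yl]-6-methyl-4-[(2-methylprop-2-enoyl)oxy]nona-2,6-dienoate
Conditions: TEMPO (10 mol%), PhI(OAc)2, CH2Cl2, rt
Reagents that add atoms: none
Why: Oxoammonium oxidation of the primary epoxy alcohol gives the cis-epoxy aldehyde under neutral conditions that do not touch the allylic bromide or the esters (the C5 descriptor changes only through CIP priorities).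

**Step 13**
Reactants: 17 methyl (2Z,4S,5R,6Z)-5-acetoxy-2-(bromomethyl)-9-[(2R,3R)-3-formyl-2-methyloxiran-2-yl]-6-methyl-4-[(2-methylprop-2-enoyl)oxy]nona-2,6-dienoate
Product: 20 (4R,5S,6S,7R,8S,9R)-9-acetoxy-4,5-epoxy-8-(methacryloyloxy)germacra-1(10)Z,11(13)-dien-6,12-olide, via allylchromium dichloride 18 (not isolated), via macrocyclic chromium alkoxide 19 (not isolated)
Conditions: CrCl2 (8 equiv), DMF, syringe-pump addition to 2 mM, rt; then 40 °C
Reagents that add atoms: none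
Why: Intramolecular Nozaki–Hiyama (chromium Barbier) allylation with in situ lactonisation closes the ten-membered ring and the α-methylene-γ-lactone in one operation, the aldehyde being attacked anti to the oxirane C5–O bond (Felkin–Anh, sets 6S) through a chair-like six-membered chromium transition state with both ring arms equatorial (6,7-anti, hence the trans-fused lactone) and on the C7 face anti to the C9 arm in the A(1,3)-minimised rotamer at C8 (sets 7R).

**Step 14**
Reactants: 20 (4R,5S,6S,7R,8S,9R)-9-acetoxy-4,5-epoxy-8-(methacryloyloxy)germacra-1(10)Z,11(13)-dien-6,12-olide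
Product: 21 (4R,5S,6S,7R,8S,9R)-9-acetoxy-4,5-epoxy-14-hydroxy-8-(methacryloyloxy)germacra-1(10)Z,11(13)-dien-6,12-olide
Conditions: SeO2 (0.3 equiv), t-BuOOH, CH2Cl2, rt
Reagents that add atoms: tert-butyl hydroperoxide, CC(C)(C)OO; selenium dioxide, O=[Se]=O
Why: Riley allylic oxidation (ene reaction, then [2,3]-sigmatropic shift) attacks the only electron-rich alkene at its more substituted end, where the C14 methyl is the only oxidisable position (C9 is an acetoxy-bearing methine), and the [2,3] step places the new CH2OH trans to C2, which keeps the ring-cis C1=C10 geometry.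

**Step 15**
Reactants: 21 (4R,5S,6S,7R,8S,9R)-9-acetoxy-4,5-epoxy-14-hydroxy-8-(methacryloyloxy)germacra-1(10)Z,11(13)-dien-6,12-olide
Product: 22 (4R,5S,6S,7R,8S,9R)-9-acetoxy-4,5-epoxy-8-(methacryloyloxy)-14-oxogermacra-1(10)E,11(13)-dien-6,12-olide
Conditions: MnO2 (activated, excess), CH2Cl2, rt
Reagents that add atoms: none
Why: MnO2 oxidises only the allylic primary alcohol to the conjugated aldehyde and leaves the oxirane, the esters and both Michael acceptors untouched (the alkene descriptor changes from Z to E only through CIP priorities).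

**Compound list**
1 | nerol, (2Z)-3,7-dimethylocta-2,6-dien-1-ol | OC/C=C(/C)CCC=C(C)C | starting material
2 | tert-butyl{[(2Z)-3,7-dimethylocta-2,6-dien-1-yl]oxy}dimethylsilane | CC(C)(C)[Si](C)(C)OC/C=C(/C)CCC=C(C)C | intermediate
3 | tert-butyl{[(2Z)-5-(3,3-dimethyloxiran-2-yl)-3-methylpent-2-en-1-yl]oxy}dimethylsilane (racemic at the oxirane CH) | CC(C)(C)[Si](C)(C)OC/C=C(/C)CCC1OC1(C)C | intermediate (not isolated)
4 | (4Z)-6-[(tert-butyldimethylsilyl)oxy]-4-methylhex-4-enal | CC(C)(C)[Si](C)(C)OC/C=C(/C)CCC=O | intermediate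
5 | tert-butyl{[(2Z,6Z)-7-iodo-3-methylocta-2,6-dien-1-yl]oxy}dimethylsilane | CC(C)(C)[Si](C)(C)OC/C=C(/C)CC/C=C(/C)I | intermediate
6 | methyl 2-bromoprop-2-enoate | C=C(Br)C(=O)OC | starting material
7 | (2E)-3-(tributylstannyl)prop-2-en-1-ol | CCCC[Sn](CCCC)(CCCC)/C=C/CO | starting material
8 | methyl (3E)-5-hydroxy-2-methylidenepent-3-enoate | OC/C=C/C(=C)C(=O)OC | intermediate
9 | methyl 2-[(2R,3R)-3-(hydroxymethyl)oxiran-2-yl]prop-2-enoate | OC[C@H]1O[C@@H]1C(=C)C(=O)OC | intermediate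
10 | methyl 2-[(2R,3S)-3-formyloxiran-2-yl]prop-2-enoate | O=C[C@H]1O[C@@H]1C(=C)C(=O)OC | intermediate
11 | dichloro[(2Z,6Z)-8-[(tert-butyldimethylsilyl)oxy]-6-methylocta-2,6-dien-2-yl]chromium | CC(C)(C)[Si](C)(C)OC/C=C(/C)CC/C=C(/C)[Cr](Cl)Cl | intermediate (not isolated)
12 | methyl 2-[(2R,3R)-3-[(1R,2Z,6Z)-8-[(tert-butyldimethylsilyl)oxy]-1-hydroxy-2,6-dimethylocta-2,6-dien-1-yl]oxiran-2-yl]prop-2-enoate | CC(C)(C)[Si](C)(C)OC/C=C(/C)CC/C=C(/C)[C@@H](O)[C@H]1O[C@@H]1C(=C)C(=O)OC | intermediate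
13 | methyl 2-[(2R,3S)-3-[(1R,2Z,6Z)-1-acetoxy-8-[(tert-butyldimethylsilyl)oxy]-2,6-dimethylocta-2,6-dien-1-yl]oxiran-2-yl]prop-2-enoate | CC(C)(C)[Si](C)(C)OC/C=C(/C)CC/C=C(/C)[C@@H](OC(C)=O)[C@H]1O[C@@H]1C(=C)C(=O)OC | intermediate
14 | methyl (2Z,4S,5R,6Z,10Z)-5-acetoxy-2-(bromomethyl)-12-[(tert-butyldimethylsilyl)oxy]-6,10-dimethyl-4-[(2-methylprop-2-enoyl)oxy]dodeca-2,6,10-trienoate | CC(C)(C)[Si](C)(C)OC/C=C(/C)CC/C=C(/C)[C@@H](OC(C)=O)[C@@H](OC(=O)C(C)=C)/C=C(\CBr)C(=O)OC | intermediate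
15 | methyl (2Z,4S,5R,6Z,10Z)-5-acetoxy-2-(bromomethyl)-12-hydroxy-6,10-dimethyl-4-[(2-methylprop-2-enoyl)oxy]dodeca-2,6,10-trienoate | OC/C=C(/C)CC/C=C(/C)[C@@H](OC(C)=O)[C@@H](OC(=O)C(C)=C)/C=C(\CBr)C(=O)OC | intermediate
16 | methyl (2Z,4S,5R,6Z)-5-acetoxy-2-(bromomethyl)-9-[(2R,3S)-3-(hydroxymethyl)-2-methyloxiran-2-yl]-6-methyl-4-[(2-methylprop-2-enoyl)oxy]nona-2,6-dienoate | OC[C@@H]1O[C@]1(C)CC/C=C(/C)[C@@H](OC(C)=O)[C@@H](OC(=O)C(C)=C)/C=C(\CBr)C(=O)OC | intermediate
17 | methyl (2Z,4S,5R,6Z)-5-acetoxy-2-(bromomethyl)-9-[(2R,3R)-3-formyl-2-methyloxiran-2-yl]-6-methyl-4-[(2-methylprop-2-enoyl)oxy]nona-2,6-dienoate | O=C[C@@H]1O[C@]1(C)CC/C=C(/C)[C@@H](OC(C)=O)[C@@H](OC(=O)C(C)=C)/C=C(\CBr)C(=O)OC | intermediate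
18 | allylchromium dichloride from 17 (CrCl2 in place of Br at C13; C7=C11 geometry mobile by 1,3-metal shift) | O=C[C@@H]1O[C@]1(C)CC/C=C(/C)[C@@H](OC(C)=O)[C@@H](OC(=O)C(C)=C)/C=C(\C[Cr](Cl)Cl)C(=O)OC | intermediate (not isolated)
19 | dichlorochromium alkoxide of the ten-membered hydroxy ester (C6–O–CrCl2, methyl acrylate arm on C7, 4R,5S,6S,7R,8S,9R) | C=C(C)C(=O)O[C@H]1[C@@H](C(=C)C(=O)OC)[C@H](O[Cr](Cl)Cl)[C@@H]2O[C@]2(C)CC/C=C(/C)[C@H]1OC(C)=O | intermediate (not isolated)
20 | (4R,5S,6S,7R,8S,9R)-9-acetoxy-4,5-epoxy-8-(methacryloyloxy)germacra-1(10)Z,11(13)-dien-6,12-olide | C=C(C)C(=O)O[C@H]1[C@H]2C(=C)C(=O)O[C@@H]2[C@@H]2O[C@]2(C)CC/C=C(/C)[C@H]1OC(C)=O | intermediate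
21 | (4R,5S,6S,7R,8S,9R)-9-acetoxy-4,5-epoxy-14-hydroxy-8-(methacryloyloxy)germacra-1(10)Z,11(13)-dien-6,12-olide | C=C(C)C(=O)O[C@H]1[C@H]2C(=C)C(=O)O[C@@H]2[C@@H]2O[C@]2(C)CC/C=C(/CO)[C@H]1OC(C)=O | intermediate
22 | (4R,5S,6S,7R,8S,9R)-9-acetoxy-4,5-epoxy-8-(methacryloyloxy)-14-oxogermacra-1(10)E,11(13)-dien-6,12-olide (CNP0121379.1) | C=C(C)C(=O)O[C@H]1[C@H]2C(=C)C(=O)O[C@@H]2[C@@H]2O[C@]2(C)CC/C=C(/C=O)[C@H]1OC(C)=O | target

**Totals**
Total step count: 15.
Longest linear sequence: 12 steps (steps 1–3 then 7–15; the branch through steps 4–6 is equally long).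

**Steps most likely to fail, with fallbacks**

1. Step 13 (ring closure). The allylchromium species carries a methacrylate on the neighbouring carbon and could lose it by 1,4-elimination, and the C6/C7 outcome rests on transition-state models for a ring system without a close precedent. The fallback generates the allyl nucleophile from the vinyl oxirane itself, so no acyloxy leaving group sits next to the metal. Setting out from acetate 13, HF·pyridine buffered with pyridine removes the silyl ether to give methyl 2-[(2R,3S)-3-[(1R,2Z,6Z)-1-acetoxy-8-hydroxy-2,6-dimethylocta-2,6-dien-1-yl]oxiran-2-yl]prop-2-enoate F1. Sharpless epoxidation with L-(+)-DIPT gives the bis-epoxy alcohol F2, and TEMPO/PhI(OAc)2 gives the bis-epoxy aldehyde F3. Pd(PPh3)4 with InI in THF at high dilution then opens only the vinyl oxirane (zerovalent palladium), and monovalent indium reduces the allylpalladium to an allylindium alkoxide that closes the ring through a chelated six-membered transition state and lactonises to the 8-hydroxy macrolactone F4. Methacrylic anhydride/DMAP esterifies the freed C8 hydroxyl and returns to the route at 20.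

2. Step 9 (acylative oxirane opening). The C9 acetate could participate and scramble the two acyl groups, or bromide could enter at C8. The fallback separates ring-opening from acylation. Setting out from 13, MgBr2·OEt2 in CH2Cl2 at −40 °C opens the oxirane at the allylic or vinylogous carbon to the bromohydrin methyl (2Z,4S,5R,6Z,10Z)-5-acetoxy-2-(bromomethyl)-12-[(tert-butyldimethylsilyl)oxy]-4-hydroxy-6,10-dimethyldodeca-2,6,10-trienoate F5. This is esterified without base (methacrylic anhydride, Sc(OTf)3 cat., MeCN, −20 °C), so neither dihydrofuran closure nor acetyl migration is triggered, and the route is rejoined at 14.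

3. Step 7 (NHK union). Aldehyde 10 is labile, and Felkin selectivity with a trans-epoxy aldehyde may be modest or reversed. The fallback sets C9 by inversion instead of by addition. Setting out from 5 and 10, the coupling is run as before and the 9-epimeric alcohol methyl 2-[(2R,3R)-3-[(1S,2Z,6Z)-8-[(tert-butyldimethylsilyl)oxy]-1-hydroxy-2,6-dimethylocta-2,6-dien-1-yl]oxiran-2-yl]prop-2-enoate F6 is taken on. Mitsunobu esterification with acetic acid (PPh3, DIAD, THF, 0 °C) inverts C9 and installs the acetate in one step, coming back to the route at 13.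

**Further compounds**
F1 | step 13 | methyl 2-[(2R,3S)-3-[(1R,2Z,6Z)-1-acetoxy-8-hydroxy-2,6-dimethylocta-2,6-dien-1-yl]oxiran-2-yl]prop-2-enoate | OC/C=C(/C)CC/C=C(/C)[C@@H](OC(C)=O)[C@H]1O[C@@H]1C(=C)C(=O)OC
F2 | step 13 | methyl 2-[(2R,3S)-3-[(1R,2Z)-1-acetoxy-5-[(2R,3S)-3-(hydroxymethyl)-2-methyloxiran-2-yl]-2-methylpent-2-en-1-yl]oxiran-2-yl]prop-2-enoate | OC[C@@H]1O[C@]1(C)CC/C=C(/C)[C@@H](OC(C)=O)[C@H]1O[C@@H]1C(=C)C(=O)OC
F3 | step 13 | methyl 2-[(2R,3S)-3-[(1R,2Z)-1-acetoxy-5-[(2R,3R)-3-formyl-2-methyloxiran-2-yl]-2-methylpent-2-en-1-yl]oxiran-2-yl]prop-2-enoate | O=C[C@@H]1O[C@]1(C)CC/C=C(/C)[C@@H](OC(C)=O)[C@H]1O[C@@H]1C(=C)C(=O)OC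
F4 | step 13 | (4R,5S,6S,7R,8S,9R)-9-acetoxy-4,5-epoxy-8-hydroxygermacra-1(10)Z,11(13)-dien-6,12-olide | O[C@H]1[C@H]2C(=C)C(=O)O[C@@H]2[C@@H]2O[C@]2(C)CC/C=C(/C)[C@H]1OC(C)=O
F5 | step 9 | methyl (2Z,4S,5R,6Z,10Z)-5-acetoxy-2-(bromomethyl)-12-[(tert-butyldimethylsilyl)oxy]-4-hydroxy-6,10-dimethyldodeca-2,6,10-trienoate | CC(C)(C)[Si](C)(C)OC/C=C(/C)CC/C=C(/C)[C@@H](OC(C)=O)[C@@H](O)/C=C(\CBr)C(=O)OC
F6 | step 7 | methyl 2-[(2R,3R)-3-[(1S,2Z,6Z)-8-[(tert-butyldimethylsilyl)oxy]-1-hydroxy-2,6-dimethylocta-2,6-dien-1-yl]oxiran-2-yl]prop-2-enoate | CC(C)(C)[Si](C)(C)OC/C=C(/C)CC/C=C(/C)[C@H](O)[C@H]1O[C@@H]1C(=C)C(=O)OC
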